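Ring A is disconnected from pyranone ring C. A resorcinol ring fused at C4a–C8a, with a free 5-OH, hydrogens at C6 and C8 and a separately masked O7, is the signature of a vinylketene–ynol ether benzannulation. In one operation a Wolff rearrangement, a ketene–alkyne [2+2] addition, a 4π ring opening and a 6π electrocyclisation form C8–C8a, C5–C6, C7–C8 and C4a–C5 and deliver the whole flavonol core with O7 silylated and O5 free. The precursor is a 2-aryl-4-pyranone from comenic acid that bears a diazoacetyl group at C6 and already carries the 3-acetate of the target; its partner is (triisopropylsilyloxy)acetylene.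

Key step: step 11

Assumption: the target is drawn as the free tris(hydrogen sulfate); it is taken to be released from its pyridinium salt on a sulfonic acid resin in the cold and freeze-dried at once, since aryl hydrogen sulfates hydrolyse autocatalytically.

Step 1
Reactants: 1 comenic acid (5-hydroxy-4-oxo-4H-pyran-2-carboxylic acid)
Product: 2 methyl comenate (methyl 5-hydroxy-4-oxo-4H-pyran-2-carboxylate)
Conditions: MeOH, H2SO4 (cat.), reflux
Reagents that add atoms: methanol, CO
Why: Fischer esterification under acid catalysis should leave the enolic 5-OH and the pyranone ring untouched.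

Step 2
Reactants: 2 methyl comenate
Product: 3 methyl 6-bromo-5-hydroxy-4-oxo-4H-pyran-2-carboxylate
Conditions: N-bromosuccinimide (1.05 equiv), MeCN, 0 → 25 °C
Reagents that add atoms: N-bromosuccinimide, O=C1CCC(=O)N1Br
Why: Electrophilic bromination of the enol should occur at C6, the only ring carbon activated by the adjacent 5-OH, while C3 is deactivated by the ester.

Step 3
Reactants: 3 methyl 6-bromo-5-hydroxy-4-oxo-4H-pyran-2-carboxylate
Product: 4 methyl 6-bromo-5-(methoxymethoxy)-4-oxo-4H-pyran-2-carboxylate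
Conditions: MOMCl, i-Pr2NEt, CH2Cl2, 0 → 25 °C
Reagents that add atoms: chloromethyl methyl ether, COCCl
Why: O-alkylation of the acidic enol hydroxyl gives the acetal ether and removes the pyranonolate that would otherwise slow oxidative addition in the cross-coupling.

Step 4
Reactants: 4 methyl 6-bromo-5-(methoxymethoxy)-4-oxo-4H-pyran-2-carboxylate; 5 3,4-bis(benzyloxy)phenylboronic acid
Product: 6 methyl 6-[3,4-bis(benzyloxy)phenyl]-5-(methoxymethoxy)-4-oxo-4H-pyran-2-carboxylate
Conditions: Pd(dppf)Cl2 (5 mol%), K3PO4, 1,4-dioxane/H2O (9:1), 70 °C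
Reagents that add atoms: none
Why: Suzuki–Miyaura coupling should be easy because the C6–Br bond is a vinylogous acyl bromide that adds readily to zerovalent palladium, and any ester hydrolysed by the base converges in step 5.

Step 5
Reactants: 6 methyl 6-[3,4-bis(benzyloxy)phenyl]-5-(methoxymethoxy)-4-oxo-4H-pyran-2-carboxylate
Product: 8 6-[3,4-bis(benzyloxy)phenyl]-5-hydroxy-4-oxo-4H-pyran-2-carboxylic acid, via lithium carboxylate 7 (not isolated)
Conditions: LiOH·H2O (1.2 equiv), THF/H2O, 0 °C; then 3 M HCl, 45 °C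
Reagents that add atoms: lithium hydroxide, [Li+].[OH-]
Why: Ester saponification with one equivalent of cold hydroxide followed by acid-catalysed acetal hydrolysis in the same flask should free both the acid and the enol, with the benzyl ethers inert to both media.

Step 6
Reactants: 8 6-[3,4-bis(benzyloxy)phenyl]-5-hydroxy-4-oxo-4H-pyran-2-carboxylic acid
Product: 10 5-acetoxy-6-[3,4-bis(benzyloxy)phenyl]-4-oxo-4H-pyran-2-carboxylic acid, via mixed anhydride 9 (not isolated)
Conditions: Ac2O (3 equiv), pyridine, 0 → 25 °C; then H2O/THF, 0 °C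
Reagents that add atoms: acetic anhydride, CC(=O)OC(C)=O; water, O (its oxygen ends in the carboxyl group only if the mixed anhydride is hydrolysed at the pyranoyl carbonyl)
Why: Pyridine-mediated O-acetylation installs the target's 3-acetate on the enol, and the far more reactive carboxylic mixed anhydride should be hydrolysed selectively in the cold aqueous quench.

Step 7
Reactants: 10 5-acetoxy-6-[3,4-bis(benzyloxy)phenyl]-4-oxo-4H-pyran-2-carboxylic acid
Product: 12 2-[3,4-bis(benzyloxy)phenyl]-6-(diazoacetyl)-4-oxo-4H-pyran-3-yl acetate, via acid chloride 11 (not isolated)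
Conditions: 1-chloro-N,N,2-trimethylprop-1-en-1-amine, CH2Cl2, 0 → 25 °C; then Me3SiCHN2 (2 equiv), THF/MeCN (1:1), 0 °C, dark
Reagents that add atoms: trimethylsilyldiazomethane, C[Si](C)(C)C=[N+]=[N-]
Why: The chloroenamine forms the acid chloride without HCl, so neither the enol acetate nor the pyranone carbonyl is attacked, and C-acylation of the silyl diazoalkane with loss of Me3SiCl (the first stage of an Arndt–Eistert sequence) should give the diazoketone.

Step 8
Reactants: 13 tetrahydrofuran; 14 triisopropylsilyl trifluoromethanesulfonate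
Product: 16 triisopropyl(vinyloxy)silane, via lithium ethenolate 15 (not isolated)
Conditions: n-BuLi, THF, 25 °C, 16 h; then TIPSOTf, −78 → 0 °C
Reagents that add atoms: none
Why: α-Lithiated tetrahydrofuran undergoes cycloreversion to ethene and the lithium enolate of acetaldehyde, which the hard silyl triflate should capture at oxygen (silyl enol ether formation).

Step 9
Reactants: 16 triisopropyl(vinyloxy)silane
Product: 18 (Z)-(2-bromoethenyloxy)triisopropylsilane, via dibromide 17 (not isolated)
Conditions: Br2, CH2Cl2, −78 °C; then Et3N, −78 → 25 °C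
Reagents that add atoms: bromine, BrBr
Why: Bromine addition and amine-induced dehydrobromination should give the β-bromo enol ether, because the bulky silyl group stays on oxygen and the α-bromo ether loses a proton instead (any E isomer is carried along).

Step 10
Reactants: 18 (Z)-(2-bromoethenyloxy)triisopropylsilane
Product: 20 (triisopropylsilyloxy)acetylene, via lithium acetylide 19 (not isolated)
Conditions: LiN(i-Pr)2 (2.2 equiv), THF, −78 °C; then AcOH, −78 °C
Reagents that add atoms: none
Why: Base-induced anti elimination of HBr (dehydrohalogenation to the alkyne) is set up by the trans arrangement of H and Br in the Z isomer, and the second equivalent of amide stores the product as its acetylide until the cold acid quench.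

Step 11
Reactants: 12 2-[3,4-bis(benzyloxy)phenyl]-6-(diazoacetyl)-4-oxo-4H-pyran-3-yl acetate; 20 (triisopropylsilyloxy)acetylene
Product: 25 2-[3,4-bis(benzyloxy)phenyl]-5-hydroxy-4-oxo-7-(triisopropylsilyloxy)-4H-chromen-3-yl acetate (3-O-acetyl-3',4'-di-O-benzyl-7-O-triisopropylsilylquercetin), via vinylketene 21 (not isolated), via cyclobutenone 22 (not isolated), via dienylketene 23 (not isolated), via cyclohexadienone 24 (not isolated)
Conditions: 20 (2 equiv), ClCH2CH2Cl (0.05 M), 440–450 nm LEDs, 20 °C, until N2 evolution ends; then 80 °C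
Reagents that add atoms: none
Why: Excitation of the diazo n–π* band, at a wavelength where neither the aryl pyranone nor the flavone product should absorb, expels N2 and the pyranonyl carbon migrates (Wolff rearrangement) to give vinylketene 21 and the C8–C8a bond; the CH terminus of the polarised siloxyalkyne then adds to the ketene carbonyl carbon in a [2+2] step (C5–C6 and C7–C8) to give cyclobutenone 22. At 80 °C 22 opens by 4π electrocyclic cleavage to dienylketene 23, which closes ring A by a thermal 6π electrocyclisation between the ketene carbon and the pyranone CH (C4a–C5), and dienone 24 enolises to the phenol. This is the Danheiser benzannulation in its diazoketone form, which is established for α,β-unsaturated and heteroaryl diazoketones with siloxyalkynes. No stereocentre remains, since the sp3 centres of racemic 22 and 24 disappear on ring opening and enolisation. The regiochemistry needed (silyloxy carbon at C7, hydrogen at C6 and C8) is fixed by the ynol ether, whose nucleophilic carbon is its CH terminus, and closure can only reach pyranone C5 because C6 carries the ketene chain. The new 5-OH is hydrogen-bonded to the C4 carbonyl, which should protect it from acylation by unreacted ketene, and the 3-acetate offers no C–H for the excited carbonyl to abstract.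

Step 12
Reactants: 25 2-[3,4-bis(benzyloxy)phenyl]-5-hydroxy-4-oxo-7-(triisopropylsilyloxy)-4H-chromen-3-yl acetate
Product: 26 2-[3,4-bis(benzyloxy)phenyl]-5,7-dihydroxy-4-oxo-4H-chromen-3-yl acetate (3-O-acetyl-3',4'-di-O-benzylquercetin)
Conditions: HF·pyridine, pyridine, THF, 0 → 25 °C
Reagents that add atoms: none
Why: Fluoride-driven desilylation should be fast because the 7-oxygen, para to the C4 carbonyl, is a vinylogous-acid leaving group, and the buffered acidic medium does not attack the acetate.

Step 13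
Reactants: 26 2-[3,4-bis(benzyloxy)phenyl]-5,7-dihydroxy-4-oxo-4H-chromen-3-yl acetate
Product: 27 2-(3,4-dihydroxyphenyl)-5,7-dihydroxy-4-oxo-4H-chromen-3-yl acetate (quercetin 3-acetate)
Conditions: H2 (1 atm), 10% Pd/C, EtOAc/THF, 25 °C
Reagents that add atoms: none
Why: Hydrogenolysis of the two benzyl aryl ethers under neutral, alcohol-free conditions should spare the acetate and the tetrasubstituted conjugated C2=C3 bond.

Step 14
Reactants: 27 2-(3,4-dihydroxyphenyl)-5,7-dihydroxy-4-oxo-4H-chromen-3-yl acetate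
Product: 29 2-[3,4-bis(sulfooxy)phenyl]-5-hydroxy-4-oxo-7-(sulfooxy)-4H-chromen-3-yl acetate, via pyridinium salt 28 (not isolated)
Conditions: SO3·pyridine (10 equiv), pyridine, 25 °C; then sulfonic acid resin (H+ form), H2O, 0 °C, freeze-dry
Reagents that add atoms: sulfur trioxide–pyridine complex, O=S(=O)([O-])[n+]1ccccc1
Why: O-sulfation of phenols with the SO3–amine complex should take the 7-, 3'- and 4'-hydroxyls and leave the 5-OH, which is the least nucleophilic because it is chelated to the C4 carbonyl; proton exchange then gives the free acid.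

Compound list
1 | comenic acid (5-hydroxy-4-oxo-4H-pyran-2-carboxylic acid) | O=C(O)c1cc(=O)c(O)co1 | starting material
2 | methyl 5-hydroxy-4-oxo-4H-pyran-2-carboxylate | COC(=O)c1cc(=O)c(O)co1 | intermediate
3 | methyl 6-bromo-5-hydroxy-4-oxo-4H-pyran-2-carboxylate | COC(=O)c1cc(=O)c(O)c(Br)o1 | intermediate
4 | methyl 6-bromo-5-(methoxymethoxy)-4-oxo-4H-pyran-2-carboxylate | COC(=O)c1cc(=O)c(OCOC)c(Br)o1 | intermediate
5 | 3,4-bis(benzyloxy)phenylboronic acid | OB(O)c1ccc(OCc2ccccc2)c(OCc2ccccc2)c1 | starting material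
6 | methyl 6-[3,4-bis(benzyloxy)phenyl]-5-(methoxymethoxy)-4-oxo-4H-pyran-2-carboxylate | COC(=O)c1cc(=O)c(OCOC)c(-c2ccc(OCc3ccccc3)c(OCc3ccccc3)c2)o1 | intermediate
7 | lithium 6-[3,4-bis(benzyloxy)phenyl]-5-(methoxymethoxy)-4-oxo-4H-pyran-2-carboxylate | [Li+].[O-]C(=O)c1cc(=O)c(OCOC)c(-c2ccc(OCc3ccccc3)c(OCc3ccccc3)c2)o1 | intermediate
8 | 6-[3,4-bis(benzyloxy)phenyl]-5-hydroxy-4-oxo-4H-pyran-2-carboxylic acid | O=C(O)c1cc(=O)c(O)c(-c2ccc(OCc3ccccc3)c(OCc3ccccc3)c2)o1 | intermediate
9 | acetic 5-acetoxy-6-[3,4-bis(benzyloxy)phenyl]-4-oxo-4H-pyran-2-carboxylic anhydride | CC(=O)OC(=O)c1cc(=O)c(OC(C)=O)c(-c2ccc(OCc3ccccc3)c(OCc3ccccc3)c2)o1 | intermediate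
10 | 5-acetoxy-6-[3,4-bis(benzyloxy)phenyl]-4-oxo-4H-pyran-2-carboxylic acid | O=C(O)c1cc(=O)c(OC(C)=O)c(-c2ccc(OCc3ccccc3)c(OCc3ccccc3)c2)o1 | intermediate
11 | 5-acetoxy-6-[3,4-bis(benzyloxy)phenyl]-4-oxo-4H-pyran-2-carbonyl chloride | O=C(Cl)c1cc(=O)c(OC(C)=O)c(-c2ccc(OCc3ccccc3)c(OCc3ccccc3)c2)o1 | intermediate
12 | 2-[3,4-bis(benzyloxy)phenyl]-6-(diazoacetyl)-4-oxo-4H-pyran-3-yl acetate | CC(=O)Oc1c(-c2ccc(OCc3ccccc3)c(OCc3ccccc3)c2)oc(C(=O)C=[N+]=[N-])cc1=O | intermediate
13 | tetrahydrofuran | C1CCOC1 | starting material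
14 | triisopropylsilyl trifluoromethanesulfonate | CC(C)[Si](C(C)C)(C(C)C)OS(=O)(=O)C(F)(F)F | starting material
15 | lithium ethenolate | [Li+].[O-]C=C | intermediate
16 | triisopropyl(vinyloxy)silane | C=CO[Si](C(C)C)(C(C)C)C(C)C | intermediate
17 | (1,2-dibromoethoxy)triisopropylsilane (racemic) | BrCC(Br)O[Si](C(C)C)(C(C)C)C(C)C | intermediate
18 | (Z)-(2-bromoethenyloxy)triisopropylsilane | Br/C=C\O[Si](C(C)C)(C(C)C)C(C)C | intermediate
19 | lithium (triisopropylsilyloxy)acetylide | [Li+].[C-]#CO[Si](C(C)C)(C(C)C)C(C)C | intermediate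
20 | (triisopropylsilyloxy)acetylene | C#CO[Si](C(C)C)(C(C)C)C(C)C | intermediate
21 | 2-[3,4-bis(benzyloxy)phenyl]-4-oxo-6-(2-oxoethenyl)-4H-pyran-3-yl acetate (vinylketene) | CC(=O)Oc1c(-c2ccc(OCc3ccccc3)c(OCc3ccccc3)c2)oc(C=C=O)cc1=O | intermediate
22 | 2-[3,4-bis(benzyloxy)phenyl]-4-oxo-6-[4-oxo-2-(triisopropylsilyloxy)cyclobut-2-en-1-yl]-4H-pyran-3-yl acetate (racemic) | CC(=O)Oc1c(-c2ccc(OCc3ccccc3)c(OCc3ccccc3)c2)oc(C2C(=O)C=C2O[Si](C(C)C)(C(C)C)C(C)C)cc1=O | intermediate
23 | 2-[3,4-bis(benzyloxy)phenyl]-4-oxo-6-[(1E)-4-oxo-2-(triisopropylsilyloxy)buta-1,3-dien-1-yl]-4H-pyran-3-yl acetate (dienylketene) | CC(=O)Oc1c(-c2ccc(OCc3ccccc3)c(OCc3ccccc3)c2)oc(/C=C(\C=C=O)O[Si](C(C)C)(C(C)C)C(C)C)cc1=O | intermediate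
24 | 2-[3,4-bis(benzyloxy)phenyl]-4,5-dioxo-7-(triisopropylsilyloxy)-4a,5-dihydro-4H-chromen-3-yl acetate (racemic keto tautomer of 25) | CC(=O)OC1=C(c2ccc(OCc3ccccc3)c(OCc3ccccc3)c2)OC2=CC(O[Si](C(C)C)(C(C)C)C(C)C)=CC(=O)C2C1=O | intermediate
25 | 2-[3,4-bis(benzyloxy)phenyl]-5-hydroxy-4-oxo-7-(triisopropylsilyloxy)-4H-chromen-3-yl acetate | CC(=O)Oc1c(-c2ccc(OCc3ccccc3)c(OCc3ccccc3)c2)oc2cc(O[Si](C(C)C)(C(C)C)C(C)C)cc(O)c2c1=O | intermediate
26 | 2-[3,4-bis(benzyloxy)phenyl]-5,7-dihydroxy-4-oxo-4H-chromen-3-yl acetate | CC(=O)Oc1c(-c2ccc(OCc3ccccc3)c(OCc3ccccc3)c2)oc2cc(O)cc(O)c2c1=O | intermediate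
27 | 2-(3,4-dihydroxyphenyl)-5,7-dihydroxy-4-oxo-4H-chromen-3-yl acetate (quercetin 3-acetate) | CC(=O)Oc1c(-c2ccc(O)c(O)c2)oc2cc(O)cc(O)c2c1=O | intermediate
28 | tris(pyridinium) salt of the target | CC(=O)Oc1c(-c2ccc(OS(=O)(=O)[O-])c(OS(=O)(=O)[O-])c2)oc2cc(OS(=O)(=O)[O-])cc(O)c2c1=O.c1cc[nH+]cc1.c1cc[nH+]cc1.c1cc[nH+]cc1 | intermediate
29 | 2-[3,4-bis(sulfooxy)phenyl]-5-hydroxy-4-oxo-7-(sulfooxy)-4H-chromen-3-yl acetate | CC(=O)Oc1c(-c2ccc(OS(=O)(=O)O)c(OS(=O)(=O)O)c2)oc2cc(OS(=O)(=O)O)cc(O)c2c1=O | target

Total step count: 14. Longest linear sequence: 11 steps (steps 1–7 and 11–14 from comenic acid); the alkyne branch (steps 8–10) joins at step 11.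

Steps most likely to fail

1. Step 11. The excited diazoketone may be diverted before rearrangement (carbene insertion or dimerisation, dipolar addition of the diazo group to the electron-rich alkyne, light taken up by the aryl pyranone), so that the ketene is not formed cleanly beside the alkyne. The fallback sets out from 12 and comes back at 25; it makes the same ketene without light and without a free carbene next to the alkyne. Diazoketone 12 is rearranged with catalytic Ag2O in wet 1,4-dioxane at 60 °C (Arndt–Eistert homologation) to [5-acetoxy-6-(3,4-bis(benzyloxy)phenyl)-4-oxo-4H-pyran-2-yl]acetic acid F1. The chloroenamine of step 7 converts F1 into [5-acetoxy-6-(3,4-bis(benzyloxy)phenyl)-4-oxo-4H-pyran-2-yl]acetyl chloride F2. Slow addition of i-Pr2NEt to F2 and alkyne 20 in toluene at 25 °C, then heating to 80 °C, dehydrochlorinates F2 to vinylketene 21, which should follow the same [2+2], 4π and 6π course (a Smith–Hoehn-type ketene–alkyne annulation) to 25.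

2. Step 14. Sulfation may overrun onto the 5-OH or stop short at the crowded catechol pair, and the acetate or a sulfate may be hydrolysed during the acidic proton exchange, with no chromatographic handle on a polyanion. The fallback sets out from 27 and comes back at 29; the sulfates are introduced as neutral protected diesters. Compound 27 is treated with 2,2,2-trichloroethyl chlorosulfate (3.3 equiv), Et3N and catalytic 4-(dimethylamino)pyridine in THF at 0 °C to give the 7,3',4'-tris(2,2,2-trichloroethyl sulfate) F3. F3 can be purified on silica and its substitution pattern secured before unmasking. Zinc dust and ammonium formate in MeCN/H2O at 25 °C then remove the three trichloroethyl groups by reductive elimination to give the tris(ammonium) trisulfate F4, and the same cold proton exchange on sulfonic acid resin gives 29.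

3. Step 10. The silyl group may migrate from oxygen to carbon in lithium acetylide 19 (a silylketene would result after the quench), and the volatile, moisture-sensitive alkyne may be lost on isolation. The fallback sets out from 14 and comes back at 20; the O–Si bond is made last, on a preformed ynolate, instead of being carried through an elimination. Acetylene is lithiated with n-BuLi in THF at −78 °C to lithium acetylide F5, which is oxidised with LiOOt-Bu (from t-BuOOH and LiN(SiMe3)2) at −78 → 0 °C to lithium ethynolate F6. The bulky triflate 14 then silylates F6 at oxygen at −78 °C to give 20 directly.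

Further compounds
F1 | step 11 | [5-acetoxy-6-(3,4-bis(benzyloxy)phenyl)-4-oxo-4H-pyran-2-yl]acetic acid | CC(=O)Oc1c(-c2ccc(OCc3ccccc3)c(OCc3ccccc3)c2)oc(CC(=O)O)cc1=O
F2 | step 11 | [5-acetoxy-6-(3,4-bis(benzyloxy)phenyl)-4-oxo-4H-pyran-2-yl]acetyl chloride | CC(=O)Oc1c(-c2ccc(OCc3ccccc3)c(OCc3ccccc3)c2)oc(CC(=O)Cl)cc1=O
F3 | step 14 | 7,3',4'-tris(2,2,2-trichloroethyl) ester of the target | CC(=O)Oc1c(-c2ccc(OS(=O)(=O)OCC(Cl)(Cl)Cl)c(OS(=O)(=O)OCC(Cl)(Cl)Cl)c2)oc2cc(OS(=O)(=O)OCC(Cl)(Cl)Cl)cc(O)c2c1=O
F4 | step 14 | tris(ammonium) salt of the target | CC(=O)Oc1c(-c2ccc(OS(=O)(=O)[O-])c(OS(=O)(=O)[O-])c2)oc2cc(OS(=O)(=O)[O-])cc(O)c2c1=O.[NH4+].[NH4+].[NH4+]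
F5 | step 10 | lithium acetylide | [Li+].[C-]#C
F6 | step 10 | lithium ethynolate | [Li+].[O-]C#C
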